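The route rests on disconnecting the C6–CH2 bond of the hydroxyethyl chain to an allyl group parked on O5 of purchased (2S)-homoeriodictyol, which supplies C2. The feature exploited lies in ring A: O5 has a single open ortho carbon, C6, since its other ortho neighbour, C4a, is the fusion atom shared with ring C, whereas O7 lies between C6 and C8. A Eu(fod)3-promoted [3,3] shift of allyl ether 5 (7-O and 4'-O as MOM ethers) thus makes the C6–C bond regiospecifically in one operation. The allyl is then cut to CH2CH2OH, and a second O5 relay through the now blocked C6 carries prenyl to C8.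

Key step: step 3

Assumption: commercial homoeriodictyol of natural origin is taken to be the (2S) enantiomer. Flavanones with a free 4'-OH can racemise by reversible opening of ring C, so its enantiomeric purity is checked by chiral HPLC, and upgraded if needed, before step 1.

Step 1
Reactants: 1 (2S)-homoeriodictyol; 2 chloromethyl methyl ether
Product: 3 (2S)-5-hydroxy-7,4'-bis-O-(methoxymethyl)homoeriodictyol
Conditions: MOMCl (2.3 equiv), then iPr2NEt (2.6 equiv, slow addition), CH2Cl2/THF, 0 °C
Reagents that add atoms: chloromethyl methyl ether, COCCl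
Why: MOM ether formation (Williamson-type O-alkylation) takes the free 7- and 4'-phenols while the 5-OH, hydrogen-bonded to the C4 carbonyl, stays untouched, and a hindered amine at 0 °C with the electrophile already present keeps the phenoxide lifetime too short for retro-oxa-Michael opening of ring C, so C2 should hold.

Step 2
Reactants: 3 (2S)-5-hydroxy-7,4'-bis-O-(methoxymethyl)homoeriodictyol; 4 allyl alcohol
Product: 5 (2S)-5-O-allyl-7,4'-bis-O-(methoxymethyl)homoeriodictyol
Conditions: allyl alcohol (1.5 equiv), PPh3 (1.5 equiv), DIAD (1.5 equiv), THF, 0 °C to rt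
Reagents that add atoms: allyl alcohol, C=CCO
Why: Mitsunobu etherification, known for the chelated 5-OH of 7,4'-protected flavanones, alkylates O5 under essentially neutral conditions and so avoids the carbonate bases that open ring C to the chalcone and would racemise C2.

Step 3
Reactants: 5 (2S)-5-O-allyl-7,4'-bis-O-(methoxymethyl)homoeriodictyol
Product: 7 (2S)-6-allyl-5-hydroxy-7,4'-bis-O-(methoxymethyl)homoeriodictyol, via C6-allyl cyclohexadienone 6 (not isolated)
Conditions: Eu(fod)3 (10 mol %; fod = 6,6,7,7,8,8,8-heptafluoro-2,2-dimethyloctane-3,5-dionate), PhCl, 110 °C, sealed tube, argon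
Reagents that add atoms: none
Why: Trivalent europium chelates the C4 carbonyl oxygen and O5, polarises the O5–CH2 bond and lowers the barrier of a concerted, chair-like [3,3] shift in which the allyl terminus bonds to C6 to give dienone 6, which loses its C6 hydrogen by enolisation to give phenol 7 and regains the O5–H···O=C4 hydrogen bond. The closest known reaction type is the Lewis-acid-catalysed aromatic Claisen rearrangement of flavonoid 5-O-allyl ethers. No ring is closed and no lasting stereocentre is made (the C6 centre of 6 vanishes on enolisation), and C2 is a spectator because neither base nor Brønsted acid is present to open ring C. The selectivity needed is C6 over C8, and it is secured by the point of attachment: the ortho carbons of O5 are C6 and C4a, and C4a is the fully substituted fusion carbon, where a shift could only give a non-aromatisable species that reverts. C8 could be reached only by a Cope shift from 6, which should be outrun by tautomerisation, all the more so for an unsubstituted allyl group that gains no steric relief by moving on. The MOM ethers should survive because Eu(fod)3 is a mild, aprotic, oxophilic Lewis acid.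

Step 4
Reactants: 7 (2S)-6-allyl-5-hydroxy-7,4'-bis-O-(methoxymethyl)homoeriodictyol
Product: 8 (2S)-5-hydroxy-7,4'-bis-O-(methoxymethyl)-6-(2-oxoethyl)homoeriodictyol
Conditions: OsO4 (2 mol %), NaIO4 (4 equiv), 2,6-lutidine (2 equiv), dioxane/H2O 3:1, rt
Reagents that add atoms: osmium tetroxide (catalytic oxygen carrier), O=[Os](=O)(=O)=O; NaIO4 (stoichiometric oxygen source), [Na+].[O-]I(=O)(=O)=O
Why: Lemieux–Johnson cleavage (catalytic dihydroxylation, then periodate glycol scission) removes the terminal CH2 of the only alkene in 7, no prenyl group being present yet, with 2,6-lutidine buffering the medium so that the MOM ethers and the sensitive arylacetaldehyde survive; 8 is carried on crude without chromatography.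

Step 5
Reactants: 8 (2S)-5-hydroxy-7,4'-bis-O-(methoxymethyl)-6-(2-oxoethyl)homoeriodictyol
Product: 9 (2S)-5-hydroxy-6-(2-hydroxyethyl)-7,4'-bis-O-(methoxymethyl)homoeriodictyol
Conditions: NaBH(OAc)3 (2.5 equiv), THF, rt; aqueous work-up
Reagents that add atoms: none
Why: This chemoselective hydride reduction works because NaBH(OAc)3 is mild enough to reduce an aliphatic aldehyde but not the C4 ketone, which is further deactivated as a chelated, trioxygenated aryl ketone, and the non-basic medium leaves C2 alone.

Step 6
Reactants: 9 (2S)-5-hydroxy-6-(2-hydroxyethyl)-7,4'-bis-O-(methoxymethyl)homoeriodictyol; 10 tert-butyldimethylsilyl chloride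
Product: 11 (2S)-6-[2-(tert-butyldimethylsilyloxy)ethyl]-5-hydroxy-7,4'-bis-O-(methoxymethyl)homoeriodictyol
Conditions: TBSCl (1.1 equiv), imidazole (2 equiv), CH2Cl2, 0 °C to rt
Reagents that add atoms: tert-butyldimethylsilyl chloride, CC(C)(C)[Si](C)(C)Cl
Why: In this silyl ether formation the unhindered primary alcohol reacts far faster than the hydrogen-bonded, doubly flanked 5-OH, and masking it is needed because a free 2-hydroxyethyl group would itself be activated and close onto O5 in the next Mitsunobu step.

Step 7
Reactants: 11 (2S)-6-[2-(tert-butyldimethylsilyloxy)ethyl]-5-hydroxy-7,4'-bis-O-(methoxymethyl)homoeriodictyol; 12 3-methylbut-2-en-1-ol (prenol)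
Product: 13 (2S)-6-[2-(tert-butyldimethylsilyloxy)ethyl]-7,4'-bis-O-(methoxymethyl)-5-O-prenylhomoeriodictyol
Conditions: prenol (2 equiv), PPh3 (2 equiv), DIAD (2 equiv), THF (concentrated), 0 °C to rt
Reagents that add atoms: 3-methylbut-2-en-1-ol, CC(C)=CCO
Why: A second Mitsunobu etherification, again base-free for the sake of C2, lets O5 attack the activated primary allylic alcohol in SN2 fashion, with a concentrated solution and excess reagents offsetting the crowding by the C6 chain.

Step 8
Reactants: 13 (2S)-6-[2-(tert-butyldimethylsilyloxy)ethyl]-7,4'-bis-O-(methoxymethyl)-5-O-prenylhomoeriodictyol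
Product: 16 (2S)-6-[2-(tert-butyldimethylsilyloxy)ethyl]-5-hydroxy-7,4'-bis-O-(methoxymethyl)-8-prenylhomoeriodictyol, via C6-quaternary ortho-dienone 14 (not isolated), via C8-prenyl para-dienone 15 (not isolated)
Conditions: Eu(fod)3 (10 mol %), PhCl, 85 °C, argon
Reagents that add atoms: none
Why: In this tandem aromatic Claisen–Cope (para-Claisen) rearrangement, known for flavonoid 5-O-prenyl ethers under Eu(fod)3, the first [3,3] shift places a 1,1-dimethylallyl group on the already substituted C6 to give 14, which cannot enolise and so passes by a second [3,3] shift to C8 (para to C5 and the only free carbon of ring A) to give 15, which tautomerises to phenol 16 with the prenyl group back in its linear form after the double allylic inversion.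

Step 9
Reactants: 16 (2S)-6-[2-(tert-butyldimethylsilyloxy)ethyl]-5-hydroxy-7,4'-bis-O-(methoxymethyl)-8-prenylhomoeriodictyol
Product: 17 laxiflorin, (2S)-5,7,4'-trihydroxy-6-(2-hydroxyethyl)-3'-methoxy-8-prenylflavanone
Conditions: 2 M aq HCl/MeOH 1:5, 45 °C, close monitoring; NaHCO3 quench to about pH 6
Reagents that add atoms: none
Why: Acid-catalysed acetal methanolysis and silyl ether solvolysis remove both MOM groups and the TBS group in one operation, a deprotection precedented for 8-prenylated flavonoids, with dilute acid, mild heating and an early quench limiting addition of O7–H to the prenyl alkene, and the fully substituted ring A cannot capture the formaldehyde equivalents released.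

Compound list
1 | (2S)-homoeriodictyol, (2S)-5,7-dihydroxy-2-(4-hydroxy-3-methoxyphenyl)chroman-4-one | COc1cc([C@@H]2CC(=O)c3c(O)cc(O)cc3O2)ccc1O | starting material
2 | chloromethyl methyl ether | COCCl | starting material
3 | (2S)-5-hydroxy-7,4'-bis-O-(methoxymethyl)homoeriodictyol | COc1cc([C@@H]2CC(=O)c3c(O)cc(OCOC)cc3O2)ccc1OCOC | intermediate
4 | allyl alcohol | C=CCO | starting material
5 | (2S)-5-O-allyl-7,4'-bis-O-(methoxymethyl)homoeriodictyol | COc1cc([C@@H]2CC(=O)c3c(OCC=C)cc(OCOC)cc3O2)ccc1OCOC | intermediate
6 | (2S)-C6-allyl cyclohexadienone: C5=O, sp3 C6 bearing H and allyl (transient configuration undefined), C7=C8 and C4a=C8a double bonds | COc1cc([C@@H]2CC(=O)C3=C(O2)C=C(OCOC)C(CC=C)C3=O)ccc1OCOC | intermediate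
7 | (2S)-6-allyl-5-hydroxy-7,4'-bis-O-(methoxymethyl)homoeriodictyol | COc1cc([C@@H]2CC(=O)c3c(O)c(CC=C)c(OCOC)cc3O2)ccc1OCOC | intermediate
8 | (2S)-5-hydroxy-7,4'-bis-O-(methoxymethyl)-6-(2-oxoethyl)homoeriodictyol | COc1cc([C@@H]2CC(=O)c3c(O)c(CC=O)c(OCOC)cc3O2)ccc1OCOC | intermediate
9 | (2S)-5-hydroxy-6-(2-hydroxyethyl)-7,4'-bis-O-(methoxymethyl)homoeriodictyol | COc1cc([C@@H]2CC(=O)c3c(O)c(CCO)c(OCOC)cc3O2)ccc1OCOC | intermediate
10 | tert-butyldimethylsilyl chloride | CC(C)(C)[Si](C)(C)Cl | starting material
11 | (2S)-6-[2-(tert-butyldimethylsilyloxy)ethyl]-5-hydroxy-7,4'-bis-O-(methoxymethyl)homoeriodictyol | COc1cc([C@@H]2CC(=O)c3c(O)c(CCO[Si](C)(C)C(C)(C)C)c(OCOC)cc3O2)ccc1OCOC | intermediate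
12 | 3-methylbut-2-en-1-ol (prenol) | CC(C)=CCO | starting material
13 | (2S)-6-[2-(tert-butyldimethylsilyloxy)ethyl]-7,4'-bis-O-(methoxymethyl)-5-O-prenylhomoeriodictyol | COc1cc([C@@H]2CC(=O)c3c(OCC=C(C)C)c(CCO[Si](C)(C)C(C)(C)C)c(OCOC)cc3O2)ccc1OCOC | intermediate
14 | (2S)-C6-quaternary ortho-dienone: C5=O, C6 bearing the silyloxyethyl chain and a 1,1-dimethylallyl group (transient configuration undefined) | COc1cc([C@@H]2CC(=O)C3=C(O2)C=C(OCOC)C(CCO[Si](C)(C)C(C)(C)C)(C(C)(C)C=C)C3=O)ccc1OCOC | intermediate
15 | (2S)-C8-prenyl para-dienone: C5=O, sp3 C8 bearing H and prenyl (transient configuration undefined), C6=C7 and C4a=C8a double bonds | COc1cc([C@@H]2CC(=O)C3=C(O2)C(CC=C(C)C)C(OCOC)=C(CCO[Si](C)(C)C(C)(C)C)C3=O)ccc1OCOC | intermediate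
16 | (2S)-6-[2-(tert-butyldimethylsilyloxy)ethyl]-5-hydroxy-7,4'-bis-O-(methoxymethyl)-8-prenylhomoeriodictyol | COc1cc([C@@H]2CC(=O)c3c(O)c(CCO[Si](C)(C)C(C)(C)C)c(OCOC)c(CC=C(C)C)c3O2)ccc1OCOC | intermediate
17 | laxiflorin, (2S)-5,7,4'-trihydroxy-6-(2-hydroxyethyl)-3'-methoxy-8-prenylflavanone | COc1cc([C@@H]2CC(=O)c3c(O)c(CCO)c(O)c(CC=C(C)C)c3O2)ccc1O | target

Total step count: 9. Longest linear sequence: 9 steps, from 1 to 17.

Steps most likely to fail

**Step 3.** Turnover may be too slow at temperatures that are still safe for C2. The chelating product may inhibit the catalyst. The Lewis acid may cleave the allyl ether, part of the material may migrate onward to C8, and prolonged heating may erode C2 through reversible opening of ring C. The fallback replaces the sigmatropic relay by halogenation and cross-coupling and sets out from 3. Iodination directed ortho to the free 5-OH with BnMe3N·ICl2 and CaCO3 in CH2Cl2/MeOH at rt should give (2S)-5-hydroxy-6-iodo-7,4'-bis-O-(methoxymethyl)homoeriodictyol F1. Stille coupling of this iodide with allyltributylstannane (Pd(PPh3)4, DMF, 80 °C) comes back to the route at 7.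

**Step 8.** The allylic O5–C bond may ionise at the Lewis acid with loss of the prenyl group. The first shift may also be unfavourable because it has to quaternise the crowded C6, so that material stays at the ether stage, and C2 may erode on extended heating. The fallback sets out from 11 and therefore also bypasses step 7. C8 is the only unsubstituted carbon of ring A and lies para to the free 5-OH, so NIS in DMF at 0 °C to rt should give (2S)-6-[2-(tert-butyldimethylsilyloxy)ethyl]-5-hydroxy-8-iodo-7,4'-bis-O-(methoxymethyl)homoeriodictyol F2. Stille coupling with tributyl(3-methylbut-2-enyl)stannane (Pd(PPh3)4, DMF, 80 °C), which is expected to couple at the stannane's CH2 terminus and give the linear prenyl group, comes back to the route at 16.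

**Step 9.** Acid may add O7–H across the prenyl double bond (chroman closure) or hydrate the alkene. MOM cleavage may stay incomplete at the mild temperature chosen, and acid-assisted opening of ring C may erode C2. The fallback moves all acid chemistry ahead of the prenyl group and ends with fluoride.
- It sets out from 9, where no alkene is present. 2 M aq HCl/MeOH at 50 °C should give (2S)-6-(2-hydroxyethyl)homoeriodictyol F3.
- TBSCl (3.3 equiv) and imidazole in DMF should then give the (2S)-7,4',2'''-tris-O-TBS ether with free chelated 5-OH F4.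
- Mitsunobu reaction with prenol 12 (PPh3, DIAD, THF) should give the (2S)-5-O-prenyl tris-O-TBS ether F5.
- Eu(fod)3 in PhCl at 85 °C should relay the prenyl group to give the (2S)-8-prenyl-5-hydroxy tris-O-TBS ether F6.
- Et3N·3HF in THF at rt removes all three silyl groups without an acid able to protonate the alkene, coming back to the route at 17.

Further compounds
F1 | step 3 | (2S)-5-hydroxy-6-iodo-7,4'-bis-O-(methoxymethyl)homoeriodictyol | COc1cc([C@@H]2CC(=O)c3c(O)c(I)c(OCOC)cc3O2)ccc1OCOC
F2 | step 8 | (2S)-6-[2-(tert-butyldimethylsilyloxy)ethyl]-5-hydroxy-8-iodo-7,4'-bis-O-(methoxymethyl)homoeriodictyol | COc1cc([C@@H]2CC(=O)c3c(O)c(CCO[Si](C)(C)C(C)(C)C)c(OCOC)c(I)c3O2)ccc1OCOC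
F3 | step 9 | (2S)-6-(2-hydroxyethyl)homoeriodictyol | COc1cc([C@@H]2CC(=O)c3c(O)c(CCO)c(O)cc3O2)ccc1O
F4 | step 9 | (2S)-7,4'-bis-O-TBS-6-[2-(tert-butyldimethylsilyloxy)ethyl]-5-hydroxyhomoeriodictyol | COc1cc([C@@H]2CC(=O)c3c(O)c(CCO[Si](C)(C)C(C)(C)C)c(O[Si](C)(C)C(C)(C)C)cc3O2)ccc1O[Si](C)(C)C(C)(C)C
F5 | step 9 | (2S)-7,4'-bis-O-TBS-6-[2-(tert-butyldimethylsilyloxy)ethyl]-5-O-prenylhomoeriodictyol | COc1cc([C@@H]2CC(=O)c3c(OCC=C(C)C)c(CCO[Si](C)(C)C(C)(C)C)c(O[Si](C)(C)C(C)(C)C)cc3O2)ccc1O[Si](C)(C)C(C)(C)C
F6 | step 9 | (2S)-7,4'-bis-O-TBS-6-[2-(tert-butyldimethylsilyloxy)ethyl]-5-hydroxy-8-prenylhomoeriodictyol | COc1cc([C@@H]2CC(=O)c3c(O)c(CCO[Si](C)(C)C(C)(C)C)c(O[Si](C)(C)C(C)(C)C)c(CC=C(C)C)c3O2)ccc1O[Si](C)(C)C(C)(C)C
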